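**Assumption:** the SMILES is taken as the definitive structure; it corresponds to 1R,3R,11S,12R and 4E,7Z in cembrane-type numbering (ring C1–C14, lactone carbons C15/C16 with the ring oxygen on C12, exo-methylene C17, methyls C18–C20 on C4, C8, C12), which is used throughout.

## Retrosynthetic overview

1. 18 ⇐ 16: fluoride unmasking and decarboxylative Mannich methylenation (C17 installed last).
2. 16 ⇐ 15: nickel-catalysed reductive alkyne–aldehyde macrocyclisation at C3–C4 (fourteen-membered ring, formed second).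
3. 15 ⇐ 14: new amine-catalysed 7-exo intramolecular malonate–enal Michael addition at C1–C15 (seven-membered lactone, formed first; sets C1).
4. 14 ⇐ 8 + 11: carboxylic-acid opening of the epoxide at C12 with inversion, acetylation, cross-metathesis.
5. 8 ⇐ neryl acetate 1: SeO2 oxidation, allylation (C13–C14), Shi epoxidation (C11/C12, first stereocentres), propynylation (C5–C6).

## Route

**Step 1**
Reactants: 1 neryl acetate [(2Z)-3,7-dimethylocta-2,6-dien-1-yl acetate]
Product: 2 (2Z,6E)-8-hydroxy-3,7-dimethylocta-2,6-dien-1-yl acetate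
Conditions: SeO2 (0.4 equiv), t-BuOOH (70% aq, 3 equiv), salicylic acid (0.1 equiv), CH2Cl2, 23 °C
Reagents that add atoms: tert-butyl hydroperoxide CC(C)(C)OO (oxygen atom, relayed through selenium dioxide O=[Se]=O)
Why: SeO2/t-BuOOH allylic oxidation (ene reaction then [2,3]-sigmatropic shift) takes the E-methyl group of the electron-rich terminal alkene because the 2,3-alkene is deactivated by the allylic acetate; no stereocentre is formed.

**Step 2**
Reactants: 2 (2Z,6E)-8-hydroxy-3,7-dimethylocta-2,6-dien-1-yl acetate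
Product: 3 (2Z,6E)-8-bromo-3,7-dimethylocta-2,6-dien-1-yl acetate
Conditions: CBr4, PPh3, CH2Cl2, 0 °C
Reagents that add atoms: carbon tetrabromide BrC(Br)(Br)Br
Why: the Appel reaction converts the primary allylic alcohol into the bromide under neutral conditions without allylic transposition and leaves the acetate untouched.

**Step 3**
Reactants: 3 (2Z,6E)-8-bromo-3,7-dimethylocta-2,6-dien-1-yl acetate
Product: 4 (2Z,6E)-3,7-dimethylundeca-2,6,10-trien-1-yl acetate
Conditions: allylMgBr (1.2 equiv), Li2CuCl4 (3 mol %), THF, −78 °C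
Reagents that add atoms: allylmagnesium bromide C=CC[Mg]Br
Why: Kochi-type copper-catalysed Grignard cross-coupling displaces the primary allylic bromide at C13 (direct SN2, α-selective in THF at low temperature) faster than the Grignard reagent attacks the acetate, so both alkene geometries are kept.

**Step 4**
Reactants: 4 (2Z,6E)-3,7-dimethylundeca-2,6,10-trien-1-yl acetate
Product: 5 (2Z)-5-[(2S,3S)-3-(but-3-en-1-yl)-3-methyloxiran-2-yl]-3-methylpent-2-en-1-yl acetate
Conditions: L-fructose-derived Shi ketone (1,2:4,5-di-O-isopropylidene-β-L-erythro-2,3-hexodiulo-2,6-pyranose, 30 mol %), KHSO5 (as Oxone, 1.4 equiv), K2CO3, Bu4NHSO4 (4 mol %), MeCN/CH2(OMe)2, aq. Na2B4O7 buffer pH 10.5, 0 °C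
Reagents that add atoms: potassium peroxymonosulfate [K+].[O-]S(=O)(=O)OO
Why: Shi asymmetric epoxidation; the chiral dioxirane attacks only the electron-rich E-trisubstituted alkene (the 2,3-alkene is deactivated by the allylic acetate, the vinyl group is monosubstituted) through the spiro transition state, and this ketone enantiomer gives the (S,S)-epoxide, fixing C11 (S) and C12 (S, inverted later).

**Step 5**
Reactants: 5 (2Z)-5-[(2S,3S)-3-(but-3-en-1-yl)-3-methyloxiran-2-yl]-3-methylpent-2-en-1-yl acetate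
Product: 6 (2Z)-5-[(2S,3S)-3-(but-3-en-1-yl)-3-methyloxiran-2-yl]-3-methylpent-2-en-1-ol
Conditions: K2CO3 (0.2 equiv), MeOH, 0 → 23 °C
Reagents that add atoms: none
Why: base-catalysed transesterification (methanolysis) removes the primary acetate, and the trisubstituted epoxide is inert to K2CO3/MeOH.

**Step 6**
Reactants: 6 (2Z)-5-[(2S,3S)-3-(but-3-en-1-yl)-3-methyloxiran-2-yl]-3-methylpent-2-en-1-ol
Product: 7 (2S,3S)-2-(but-3-en-1-yl)-3-[(3Z)-5-chloro-3-methylpent-3-en-1-yl]-2-methyloxirane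
Conditions: MsCl, LiCl, 2,4,6-collidine, DMF, 0 °C
Reagents that add atoms: lithium chloride [Li+].[Cl-] and methanesulfonyl chloride CS(=O)(=O)Cl (either can supply the chloride)
Why: Collington–Meyers chlorination (mesylate formed and displaced in situ by chloride) gives the primary allylic chloride without rearrangement or Z/E change under non-acidic conditions that spare the epoxide.

**Step 7**
Reactants: 7 (2S,3S)-2-(but-3-en-1-yl)-3-[(3Z)-5-chloro-3-methylpent-3-en-1-yl]-2-methyloxirane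
Product: 8 (2S,3S)-2-(but-3-en-1-yl)-2-methyl-3-[(3Z)-3-methyloct-3-en-6-yn-1-yl]oxirane
Conditions: propyne (5 equiv), CuI (20 mol %), NaI (20 mol %), K2CO3 (1.5 equiv), DMF, 23 °C
Reagents that add atoms: propyne CC#C
Why: copper-acetylide alkylation (copper-mediated coupling of a terminal alkyne with an allylic halide) forms C5–C6 by substitution at the primary carbon, giving the skipped enyne with the 7Z alkene intact.

**Step 8**
Reactants: 9 Meldrum's acid (2,2-dimethyl-1,3-dioxane-4,6-dione), 10 2-(trimethylsilyl)ethanol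
Product: 11 3-oxo-3-[2-(trimethylsilyl)ethoxy]propanoic acid (mono-2-(trimethylsilyl)ethyl malonate)
Conditions: toluene, 100 °C
Reagents that add atoms: none
Why: thermal alcoholysis of Meldrum's acid opens the dioxanedione to the malonic half-ester with loss of acetone.

**Step 9**
Reactants: 8 (2S,3S)-2-(but-3-en-1-yl)-2-methyl-3-[(3Z)-3-methyloct-3-en-6-yn-1-yl]oxirane, 11 3-oxo-3-[2-(trimethylsilyl)ethoxy]propanoic acid
Product: 13 (5R,6S,9Z)-6-acetoxy-5,9-dimethyltetradeca-1,9-dien-12-yn-5-yl 2-(trimethylsilyl)ethyl malonate, via hydroxy malonate 12 (not isolated)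
Conditions: 11 (3 equiv), CH2Cl2 (1 M), 23 → 35 °C; cold aq. NaHCO3 wash; then Ac2O, pyridine, DMAP (5 mol %), CH2Cl2, 0 °C
Reagents that add atoms: acetic anhydride CC(=O)OC(C)=O
Why: acidolysis of a 2,2,3-trisubstituted epoxide by a carboxylic acid occurs at the tertiary carbon with inversion (borderline SN2 opening), turning C12 from S into R while C11 stays S, and immediate acetylation of the freed secondary hydroxyl blocks tertiary-to-secondary acyl migration.

**Step 10**
Reactants: 13 (5R,6S,9Z)-6-acetoxy-5,9-dimethyltetradeca-1,9-dien-12-yn-5-yl 2-(trimethylsilyl)ethyl malonate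
Product: 14 (2E,6R,7S,10Z)-7-acetoxy-6,10-dimethyl-1-oxopentadeca-2,10-dien-13-yn-6-yl 2-(trimethylsilyl)ethyl malonate
Conditions: crotonaldehyde (5 equiv), second-generation Hoveyda–Grubbs catalyst RuCl2(H2IMes)(=CH-C6H4-2-OiPr) (5 mol %), CH2Cl2, 40 °C
Reagents that add atoms: (E)-crotonaldehyde C/C=C/C=O
Why: olefin cross-metathesis of the terminal alkene with excess crotonaldehyde gives the E-enal (C1=C2–C3HO), the trisubstituted alkene and the methyl-capped alkyne being much less reactive towards the ruthenium carbene.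

**Step 11**
Reactants: 14 (2E,6R,7S,10Z)-7-acetoxy-6,10-dimethyl-1-oxopentadeca-2,10-dien-13-yn-6-yl 2-(trimethylsilyl)ethyl malonate
Product: 15 2-(trimethylsilyl)ethyl (4R,7R)-7-[(1S,4Z)-1-acetoxy-4-methylnon-4-en-7-yn-1-yl]-7-methyl-2-oxo-4-(2-oxoethyl)oxepane-3-carboxylate (both epimers at ring C3, which is C15 of the target)
Conditions: (S)-2-{bis[3,5-bis(trifluoromethyl)phenyl][(trimethylsilyl)oxy]methyl}pyrrolidine (20 mol %), PhCO2H (20 mol %), EtOH/CH2Cl2 4:1 (0.01 M), 0 → 23 °C, 72 h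
Reagents that add atoms: none
Why: Proposed new method: an enantioselective diarylprolinol-silyl-ether-catalysed intramolecular Michael addition in which a malonate tethered through a tertiary ester closes a seven-membered lactone; the catalyst forms an E,s-trans iminium ion with the enal, the diaryl(silyloxy)methyl group blocks the Si face of C1, and the enolised malonate adds 7-exo-trig to the Re face to give C1 (R) under catalyst control (C12 is 1,4-remote and the tether is flexible), high dilution suppresses the intermolecular pathway and reversibility of the addition lets the slow ring closure accumulate; the closest known reactions are the intermolecular diarylprolinol-silyl-ether-catalysed addition of malonates to enals and amine-catalysed intramolecular Michael cyclisations to five- and six-membered rings.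

**Step 12**
Reactants: 15 2-(trimethylsilyl)ethyl (4R,7R)-7-[(1S,4Z)-1-acetoxy-4-methylnon-4-en-7-yn-1-yl]-7-methyl-2-oxo-4-(2-oxoethyl)oxepane-3-carboxylate
Product: 16 2-(trimethylsilyl)ethyl (1R,3R,4E,7Z,11S,12R)-11-acetoxy-4,8,12-trimethyl-14-oxo-3-[(triethylsilyl)oxy]-13-oxabicyclo[10.3.2]heptadeca-4,7-diene-15-carboxylate (C15 epimers)
Conditions: Ni(cod)2 (zerovalent nickel, 30 mol %), IMes (1,3-dimesitylimidazol-2-ylidene, 30 mol %, premixed), Et3SiH (5 equiv), THF, 0.003 M (slow addition of 15), 23 °C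
Reagents that add atoms: triethylsilane CC[SiH](CC)CC
Why: nickel-catalysed reductive alkyne–aldehyde coupling (Montgomery-type ynal macrocyclisation); oxidative cyclisation with the small carbene ligand forms the C3–C4 bond at the methyl-bearing alkyne carbon (endocyclic mode), σ-bond metathesis with the silane gives the 4E alkene by syn addition, and C3 is set by macrocyclic substrate control, 3R being the planned epimer and the least secure stereochemical call of the route.

**Step 13**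
Reactants: 16 2-(trimethylsilyl)ethyl (1R,3R,4E,7Z,11S,12R)-11-acetoxy-4,8,12-trimethyl-14-oxo-3-[(triethylsilyl)oxy]-13-oxabicyclo[10.3.2]heptadeca-4,7-diene-15-carboxylate
Product: 18 target (1R,3R,4E,7Z,11S,12R)-3-hydroxy-4,8,12-trimethyl-15-methylidene-14-oxo-13-oxabicyclo[10.3.2]heptadeca-4,7-dien-11-yl acetate, via malonic half-acid 17 (not isolated)
Conditions: Bu4NF/AcOH (1:1, 5 equiv), THF/DMF, 23 °C; then 37% aq. HCHO (10 equiv), Et2NH (2 equiv), NaOAc/AcOH, THF, 45 °C
Reagents that add atoms: formaldehyde C=O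
Why: buffered fluoride cleaves the 2-(trimethylsilyl)ethyl ester (β-elimination to ethene) and the silyl ether without generating a free C3 alkoxide, and the malonic half-acid then undergoes decarboxylative Mannich methylenation (Mannich reaction, loss of CO2 and amine) to the α-methylene lactone without touching any stereocentre.

## Compound list

1 | neryl acetate, (2Z)-3,7-dimethylocta-2,6-dien-1-yl acetate | CC(=O)OC/C=C(/C)CCC=C(C)C | starting material
2 | (2Z,6E)-8-hydroxy-3,7-dimethylocta-2,6-dien-1-yl acetate | CC(=O)OC/C=C(/C)CC/C=C(\C)CO | intermediate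
3 | (2Z,6E)-8-bromo-3,7-dimethylocta-2,6-dien-1-yl acetate | CC(=O)OC/C=C(/C)CC/C=C(\C)CBr | intermediate
4 | (2Z,6E)-3,7-dimethylundeca-2,6,10-trien-1-yl acetate | CC(=O)OC/C=C(/C)CC/C=C(\C)CCC=C | intermediate
5 | (2Z)-5-[(2S,3S)-3-(but-3-en-1-yl)-3-methyloxiran-2-yl]-3-methylpent-2-en-1-yl acetate | CC(=O)OC/C=C(/C)CC[C@@H]1O[C@@]1(C)CCC=C | intermediate
6 | (2Z)-5-[(2S,3S)-3-(but-3-en-1-yl)-3-methyloxiran-2-yl]-3-methylpent-2-en-1-ol | OC/C=C(/C)CC[C@@H]1O[C@@]1(C)CCC=C | intermediate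
7 | (2S,3S)-2-(but-3-en-1-yl)-3-[(3Z)-5-chloro-3-methylpent-3-en-1-yl]-2-methyloxirane | ClC/C=C(/C)CC[C@@H]1O[C@@]1(C)CCC=C | intermediate
8 | (2S,3S)-2-(but-3-en-1-yl)-2-methyl-3-[(3Z)-3-methyloct-3-en-6-yn-1-yl]oxirane | CC#CC/C=C(/C)CC[C@@H]1O[C@@]1(C)CCC=C | intermediate
9 | Meldrum's acid, 2,2-dimethyl-1,3-dioxane-4,6-dione | CC1(C)OC(=O)CC(=O)O1 | starting material
10 | 2-(trimethylsilyl)ethanol | C[Si](C)(C)CCO | starting material
11 | 3-oxo-3-[2-(trimethylsilyl)ethoxy]propanoic acid | OC(=O)CC(=O)OCC[Si](C)(C)C | intermediate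
12 | (5R,6S,9Z)-6-hydroxy-5,9-dimethyltetradeca-1,9-dien-12-yn-5-yl 2-(trimethylsilyl)ethyl malonate | CC#CC/C=C(/C)CC[C@H](O)[C@@](C)(CCC=C)OC(=O)CC(=O)OCC[Si](C)(C)C | intermediate
13 | (5R,6S,9Z)-6-acetoxy-5,9-dimethyltetradeca-1,9-dien-12-yn-5-yl 2-(trimethylsilyl)ethyl malonate | CC#CC/C=C(/C)CC[C@H](OC(C)=O)[C@@](C)(CCC=C)OC(=O)CC(=O)OCC[Si](C)(C)C | intermediate
14 | (2E,6R,7S,10Z)-7-acetoxy-6,10-dimethyl-1-oxopentadeca-2,10-dien-13-yn-6-yl 2-(trimethylsilyl)ethyl malonate | CC#CC/C=C(/C)CC[C@H](OC(C)=O)[C@@](C)(CC/C=C/C=O)OC(=O)CC(=O)OCC[Si](C)(C)C | intermediate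
15 | 2-(trimethylsilyl)ethyl (4R,7R)-7-[(1S,4Z)-1-acetoxy-4-methylnon-4-en-7-yn-1-yl]-7-methyl-2-oxo-4-(2-oxoethyl)oxepane-3-carboxylate (C3 epimers) | O=CC[C@H]1CC[C@@](C)(OC(=O)C1C(=O)OCC[Si](C)(C)C)[C@@H](OC(C)=O)CC/C(C)=C\CC#CC | intermediate
16 | 2-(trimethylsilyl)ethyl (1R,3R,4E,7Z,11S,12R)-11-acetoxy-4,8,12-trimethyl-14-oxo-3-[(triethylsilyl)oxy]-13-oxabicyclo[10.3.2]heptadeca-4,7-diene-15-carboxylate (C15 epimers) | O=C(OCC[Si](C)(C)C)C1C(=O)O[C@]2(C)CC[C@@H]1C[C@@H](O[Si](CC)(CC)CC)/C(C)=C/C/C=C(/C)CC[C@@H]2OC(C)=O | intermediate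
17 | (1R,3R,4E,7Z,11S,12R)-11-acetoxy-3-hydroxy-4,8,12-trimethyl-14-oxo-13-oxabicyclo[10.3.2]heptadeca-4,7-diene-15-carboxylic acid (C15 epimers) | OC(=O)C1C(=O)O[C@]2(C)CC[C@@H]1C[C@@H](O)/C(C)=C/C/C=C(/C)CC[C@@H]2OC(C)=O | intermediate
18 | (1R,3R,4E,7Z,11S,12R)-3-hydroxy-4,8,12-trimethyl-15-methylidene-14-oxo-13-oxabicyclo[10.3.2]heptadeca-4,7-dien-11-yl acetate (CNP0130972.5) | C=C1C(=O)O[C@]2(C)CC[C@@H]1C[C@@H](O)/C(C)=C/C/C=C(/C)CC[C@@H]2OC(C)=O | target

## Step count and risks

Total steps: 13. Longest linear sequence: 12 (steps 1–7 and 9–13; step 8 is a one-step side branch).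

**Step 11 (the new seven-membered iminium Michael cyclisation).** Risks: slow 7-ring closure, oligomerisation, or a mismatched bias from C12. The fallback sets out from 8 and returns at 15; it builds the C1–C15 bond intermolecularly by established chemistry and closes the lactone afterwards.
- Cross-metathesis of 8 with crotonaldehyde (same ruthenium catalyst) gives (2E)-5-{(2S,3S)-2-methyl-3-[(3Z)-3-methyloct-3-en-6-yn-1-yl]oxiran-2-yl}pent-2-enal F1.
- Half-ester 11 is allylated (allyl bromide, K2CO3, DMF) to allyl 2-(trimethylsilyl)ethyl malonate F2.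
- The same diarylprolinol silyl ether (10 mol %, EtOH, 0 °C) adds F2 to F1 in the known intermolecular malonate–enal Michael reaction, giving the open-chain adduct allyl 2-(trimethylsilyl)ethyl 2-{(3R)-1-oxo-5-[(2S,3S)-epoxide]pentan-3-yl}malonate F3 with C1 (R).
- Pd(PPh3)4 (zerovalent palladium) with TolSO2Na removes the allyl ester to give the malonic half-acid F4.
- Camphorsulfonic acid (5 mol %, CH2Cl2) closes the lactone by 7-exo opening of the epoxide at C12 with inversion, giving the hydroxy lactone 2-(trimethylsilyl)ethyl (4R,7R)-7-[(1S,4Z)-1-hydroxy-4-methylnon-4-en-7-yn-1-yl]-7-methyl-2-oxo-4-(2-oxoethyl)oxepane-3-carboxylate F5.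
- Ac2O/pyridine acetylates O11 to give 15.

**Step 12 (nickel macrocyclisation).** Risks: endo/exo regiochemistry, which is ligand-tunable, and above all the C3 configuration. The fallback sets out from 16 (obtained as a C3 epimer mixture or as the wrong epimer) and returns at 17; it replaces substrate control by reagent control.
- PPTS/MeOH removes the triethylsilyl group to give the C3-epimeric macrocyclic alcohols F6.
- Dess–Martin periodinane/NaHCO3 gives the macrocyclic 3-oxo enone F7.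
- (S)-2-methyl-CBS-oxazaborolidine with catecholborane (toluene, −78 °C) reduces the α-methyl enone to the (3R)-alcohol F8.
- Bu4NF/AcOH then delivers 17, which is methylenated as in step 13.

**Step 9 (intermolecular acidolysis of the epoxide).** Risks: competing cation–alkene cyclisation or rearrangement, and acyl migration. The fallback sets out from 8 and returns at 13; it separates C–O bond formation from acylation.
- HClO4 (cat.) in THF/H2O at 0 °C hydrolyses the epoxide, water entering at C12 with inversion, to give (5R,6S,9Z)-5,9-dimethyltetradeca-1,9-dien-12-yne-5,6-diol F9.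
- Ac2O/pyridine acetylates only the secondary hydroxyl to give (5R,6S,9Z)-5-hydroxy-5,9-dimethyltetradeca-1,9-dien-12-yn-6-yl acetate F10.
- The acid chloride 2-(trimethylsilyl)ethyl 3-chloro-3-oxopropanoate F11 (from 11, oxalyl chloride, cat. DMF) acylates the tertiary hydroxyl through its acylketene (pyridine, CH2Cl2, 0 °C) to give 13.

## Further compounds

F1 | step 11 | (2E)-5-{(2S,3S)-2-methyl-3-[(3Z)-3-methyloct-3-en-6-yn-1-yl]oxiran-2-yl}pent-2-enal | CC#CC/C=C(/C)CC[C@@H]1O[C@@]1(C)CC/C=C/C=O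
F2 | step 11 | allyl 2-(trimethylsilyl)ethyl malonate | C=CCOC(=O)CC(=O)OCC[Si](C)(C)C
F3 | step 11 | allyl 2-(trimethylsilyl)ethyl 2-{(3R)-1-oxo-5-[(2S,3S)-2-methyl-3-((3Z)-3-methyloct-3-en-6-yn-1-yl)oxiran-2-yl]pentan-3-yl}malonate | O=CC[C@@H](CC[C@]1(C)O[C@H]1CC/C(C)=C\CC#CC)C(C(=O)OCC=C)C(=O)OCC[Si](C)(C)C
F4 | step 11 | 2-{(3R)-1-oxo-5-[(2S,3S)-2-methyl-3-((3Z)-3-methyloct-3-en-6-yn-1-yl)oxiran-2-yl]pentan-3-yl}-3-oxo-3-[2-(trimethylsilyl)ethoxy]propanoic acid | O=CC[C@@H](CC[C@]1(C)O[C@H]1CC/C(C)=C\CC#CC)C(C(=O)O)C(=O)OCC[Si](C)(C)C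
F5 | step 11 | 2-(trimethylsilyl)ethyl (4R,7R)-7-[(1S,4Z)-1-hydroxy-4-methylnon-4-en-7-yn-1-yl]-7-methyl-2-oxo-4-(2-oxoethyl)oxepane-3-carboxylate | O=CC[C@H]1CC[C@@](C)(OC(=O)C1C(=O)OCC[Si](C)(C)C)[C@@H](O)CC/C(C)=C\CC#CC
F6 | step 12 | 2-(trimethylsilyl)ethyl (1R,4E,7Z,11S,12R)-11-acetoxy-3-hydroxy-4,8,12-trimethyl-14-oxo-13-oxabicyclo[10.3.2]heptadeca-4,7-diene-15-carboxylate (C3 epimers) | O=C(OCC[Si](C)(C)C)C1C(=O)O[C@]2(C)CC[C@@H]1CC(O)/C(C)=C/C/C=C(/C)CC[C@@H]2OC(C)=O
F7 | step 12 | 2-(trimethylsilyl)ethyl (1R,4E,7Z,11S,12R)-11-acetoxy-4,8,12-trimethyl-3,14-dioxo-13-oxabicyclo[10.3.2]heptadeca-4,7-diene-15-carboxylate | O=C(OCC[Si](C)(C)C)C1C(=O)O[C@]2(C)CC[C@@H]1CC(=O)/C(C)=C/C/C=C(/C)CC[C@@H]2OC(C)=O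
F8 | step 12 | 2-(trimethylsilyl)ethyl (1R,3R,4E,7Z,11S,12R)-11-acetoxy-3-hydroxy-4,8,12-trimethyl-14-oxo-13-oxabicyclo[10.3.2]heptadeca-4,7-diene-15-carboxylate | O=C(OCC[Si](C)(C)C)C1C(=O)O[C@]2(C)CC[C@@H]1C[C@@H](O)/C(C)=C/C/C=C(/C)CC[C@@H]2OC(C)=O
F9 | step 9 | (5R,6S,9Z)-5,9-dimethyltetradeca-1,9-dien-12-yne-5,6-diol | CC#CC/C=C(/C)CC[C@H](O)[C@](C)(O)CCC=C
F10 | step 9 | (5R,6S,9Z)-5-hydroxy-5,9-dimethyltetradeca-1,9-dien-12-yn-6-yl acetate | CC#CC/C=C(/C)CC[C@H](OC(C)=O)[C@](C)(O)CCC=C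
F11 | step 9 | 2-(trimethylsilyl)ethyl 3-chloro-3-oxopropanoate | ClC(=O)CC(=O)OCC[Si](C)(C)C
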